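**Plan**

- Retrosynthesis: the C6–O ester bond to p-coumaric acid is cut first, then C4=C15 (back to a C4 ketone), then an allyl ester is placed on C5, and ring B is opened at C9–C10 and C5–C6 (retro-[4+2]).
- Enabling feature: in ring A, C4 (the later methylene carbon), C5 (ring-fusion CH) and C10 (methyl-bearing quaternary carbon) are the carbonyl, α- and β-carbons of a 3-methylcyclohex-2-enone. C6(O)–C7(iPr)–C8–C9 of ring B is a 1-oxy-2-isopropylbuta-1,3-diene. An ester on C5 turns the enone into a two-point-binding dienophile and is removed afterwards.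
- Forward: ring A is made first (acetoacetate dianion alkylation, Knoevenagel closure) and the diene comes from isovaleraldehyde. Ring B is closed by the Diels–Alder step; decarboxylation, desilylation, hydrogenation, C5 equilibration, C4 methylenation and esterification follow.
- Stereochemistry: C10 comes from the chiral copper bis(oxazoline) catalyst, and C6 from ketone-endo addition of the (E)-silyl enol ether. C7 comes from hydroxyl-directed hydrogenation, and C5 from equilibration of the decalone to the trans ring fusion.

Key step: step 6

**Remarks**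

- Eudesmane numbering is used for the bicyclic compounds (C4 carbonyl/methylene carbon, C5 fusion carbon, C6 oxygenated, C7 isopropyl-bearing, C10 methyl-bearing); β is the face of the C10 methyl. The target is (5S,6S,7S,10R): trans-fused, 6α-O and 7β-isopropyl both equatorial.
- The ligand enantiomer in step 6 is the one that gives the configuration drawn for 12, through a square-planar chelate with the diene lying over the ring ketone.
- Decarboxylation leaves C5 as a CH of either configuration. Compounds 14–16 are carried as C5 epimers and converge in step 10.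

**Route**

Step 1
Reactants: 1 allyl acetoacetate; 2 2-(2-bromoethyl)-2-methyl-1,3-dioxolane
Product: 3 allyl 6-(2-methyl-1,3-dioxolan-2-yl)-3-oxohexanoate
Conditions: NaH, THF, 0 °C; n-BuLi, 0 °C; 2, 0 °C → rt; AcOH quench
Reagents that add atoms: none
Why: Weiler γ-alkylation of the acetoacetate dianion: the terminal carbanion is the more nucleophilic site and displaces the primary bromide by SN2 while the ketal keeps the second ketone masked.

Step 2
Reactants: 3 allyl 6-(2-methyl-1,3-dioxolan-2-yl)-3-oxohexanoate
Product: 5 allyl 2-methyl-6-oxocyclohex-1-ene-1-carboxylate, via allyl 3,7-dioxooctanoate 4 (not isolated)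
Conditions: 2 M HCl, THF, rt; then piperidine (cat.), AcOH (cat.), toluene, 80 °C, –H2O
Reagents that add atoms: none
Why: Ketal hydrolysis frees the methyl ketone and an amine/acid-catalysed intramolecular Knoevenagel condensation of the active methylene onto it closes the six-membered ring and dehydrates to the conjugated tetrasubstituted alkene, the enolised β-keto ester carbonyl being a poor electrophile for the alternative aldol.

Step 3
Reactants: 6 isovaleraldehyde
Product: 7 N-(3-methylbutylidene)cyclohexanamine
Conditions: cyclohexylamine, Et2O, 0 °C → rt, K2CO3 (drying)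
Reagents that add atoms: cyclohexylamine, NC1CCCCC1
Why: Imine condensation of an unhindered aldehyde with a primary amine, driven by removal of water, provides the aza-enolate precursor for a directed aldol.

Step 4
Reactants: 7 N-(3-methylbutylidene)cyclohexanamine; 8 acetaldehyde
Product: 10 (E)-2-isopropylbut-2-enal, via aldol imine 9 (not isolated)
Conditions: LDA, THF, –78 → 0 °C; MeCHO, –78 °C; then aq. oxalic acid, reflux
Reagents that add atoms: water, O
Why: Wittig directed aldol condensation: the lithiated imine adds to acetaldehyde without self-condensation of either aldehyde, and acid hydrolysis with dehydration gives the conjugated enal, whose alkene geometry is lost in the next step and so does not matter.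

Step 5
Reactants: 10 (E)-2-isopropylbut-2-enal
Product: 11 (E)-1-(tert-butyldimethylsilyloxy)-2-isopropylbuta-1,3-diene
Conditions: TBSOTf, Et3N, Et2O, 0 °C → rt; distil
Reagents that add atoms: tert-butyldimethylsilyl triflate, CC(C)(C)[Si](C)(C)OS(=O)(=O)C(F)(F)F
Why: O-Silylation followed by amine deprotonation at the γ-methyl (vinylogous silyl enol ether formation, as with tiglic aldehyde) gives the linear 1-silyloxy diene, the s-trans conformation of the enal placing the silyloxy group trans to the vinyl group.

Step 6
Reactants: 5 allyl 2-methyl-6-oxocyclohex-1-ene-1-carboxylate; 11 (E)-1-(tert-butyldimethylsilyloxy)-2-isopropylbuta-1,3-diene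
Product: 12 allyl (4aR,8S,8aS)-8-(tert-butyldimethylsilyloxy)-7-isopropyl-4a-methyl-1-oxo-1,2,3,4,4a,5,8,8a-octahydronaphthalene-8a-carboxylate (cis-fused; 10β-Me; 5β-CO2allyl; 6α-OTBS; C7=C8)
Conditions: the appropriate enantiomer of [Cu(t-Bu-box)](SbF6)2 (10 mol %), 4 Å MS, CH2Cl2, –20 °C → rt
Reagents that add atoms: none
Why: Proposed new method: the β-keto ester of 5 binds the cationic copper(II) bis(oxazoline) through both carbonyls, which lowers the LUMO of the tetrasubstituted alkene and holds it in the square plane of the complex, and the silyloxy diene then adds either in a concerted asynchronous intermolecular [4+2] or by vinylogous Mukaiyama–Michael attack of its CH2 terminus on C10 followed by 6-exo-trig closure of the copper enolate carbon C5 onto the silyl oxocarbenium carbon C6, both paths closing the six-membered ring B through C9–C10 and C5–C6. The closest known reactions are the Lewis acid Diels–Alder reactions of 2-alkoxycarbonylcyclohex-2-enones and the copper bis(oxazoline) Diels–Alder and Mukaiyama–Michael reactions of two-point-binding acceptors; the new element is the β-methyl group, which makes the alkene tetrasubstituted and both new ring-fusion carbons quaternary. Regiochemistry follows from the polarisation of the 1-silyloxy diene, whose unsubstituted and most nucleophilic terminus C9 attacks the β-carbon C10 while the oxygenated terminus bonds to C5, and sterics act in the same direction. C10 is set by the ligand, whose tert-butyl groups shield one face of the chelated alkene, and C5 follows from C10 because the addition is suprafacial, which gives the cis fusion with methyl and ester on the same face. C6 is set by the (E) geometry of the silyl enol ether together with the ketone-endo arrangement usual for these dienophiles, which places the silyloxy group cis to C4 and trans to the angular methyl. The step needs face, regio and endo selectivity at once, and these are secured by the rigid chelate, the silyloxy polarisation and the ring ketone lying under the diene.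

Step 7
Reactants: 12 cis-fused Diels–Alder adduct
Product: 14 (4aR,8R)-8-(tert-butyldimethylsilyloxy)-7-isopropyl-4a-methyl-3,4,4a,5,8,8a-hexahydronaphthalen-1(2H)-one (6α-OTBS; C7=C8; both C5 epimers), via β-keto acid 13 (not isolated)
Conditions: Pd(OAc)2 (5 mol %), PPh3 (20 mol %), HCO2H, Et3N, THF, rt → 40 °C
Reagents that add atoms: none
Why: Tsuji palladium-catalysed deallylation with formate as hydride donor reduces the π-allyl unit to propene and the β-keto acid loses CO2 through its enol under nearly neutral conditions, so the alkene and the silyl ether survive; the silyl ether is kept on at this stage because the free β-hydroxy β-keto ester would be open to retro-aldol ring opening.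

Step 8
Reactants: 14 silyloxy enone-free ketone (C5 epimers)
Product: 15 (4aR,8R)-8-hydroxy-7-isopropyl-4a-methyl-3,4,4a,5,8,8a-hexahydronaphthalen-1(2H)-one (6α-OH; C7=C8; both C5 epimers)
Conditions: 48 % aq. HF, MeCN, 0 °C → rt
Reagents that add atoms: none
Why: Acidic fluoride desilylation of the secondary allylic TBS ether avoids the basic conditions under which the ketol with its C7=C8 bond could open by retro-aldol or lose the β-oxygen by E1cB, and C6 is not touched.

Step 9
Reactants: 15 allylic alcohol ketone (C5 epimers)
Product: 16 (4aR,7S,8S)-8-hydroxy-7-isopropyl-4a-methyloctahydronaphthalen-1(2H)-one (6α-OH; 7β-iPr; both C5 epimers)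
Conditions: [Ir(cod)(PCy3)(py)]PF6 (5–10 mol %), H2 (1 atm), CH2Cl2, rt
Reagents that add atoms: none
Why: Hydroxyl-directed hydrogenation with Crabtree's catalyst: iridium bound to the 6α-hydroxyl delivers hydrogen to the α face of C7=C8 in either C5 epimer, so H-7 is cis to the hydroxyl and the isopropyl group ends β, trans to the oxygen.

Step 10
Reactants: 16 saturated ketol (C5 epimers)
Product: 17 (4aR,7S,8S,8aS)-8-hydroxy-7-isopropyl-4a-methyloctahydronaphthalen-1(2H)-one (trans-fused; 5α-H; 6α-OH; 7β-iPr; 10β-Me)
Conditions: K2CO3, MeOH, rt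
Reagents that add atoms: none
Why: Base-mediated enolisation equilibrates C5 to the trans-fused decalone, in which hydroxyl and isopropyl are equatorial and the hydroxyl is hydrogen-bonded to the C4 carbonyl, while the equatorial C6–O bond lies near the enolate plane and so is poorly aligned for E1cB dehydration, and any retro-aldol/aldol exchange leads to the same all-equatorial isomer.

Step 11
Reactants: 17 trans-fused ketol
Product: 18 (1S,2S,4aR,8aS)-2-isopropyl-4a-methyl-8-methylidenedecahydronaphthalen-1-ol (eudesm-4(15)-en-6α-ol)
Conditions: Zn, CH2Br2, TiCl4 (pre-formed Lombardo reagent, excess), THF–CH2Cl2, 0 °C → rt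
Reagents that add atoms: dibromomethane, BrCBr
Why: Takai–Lombardo methylenation: the non-basic zinc/titanium methylene reagent converts hindered, enolisable ketones into methylene compounds without epimerisation at C5 or retro-aldol, and used in excess it tolerates the free hydroxyl.

Step 12
Reactants: 19 p-coumaric acid
Product: 21 (E)-3-[4-(tert-butyldimethylsilyloxy)phenyl]prop-2-enoic acid, via bis-silyl derivative 20 (not isolated)
Conditions: TBSCl (2.5 equiv), imidazole, DMF, rt; then AcOH–THF–H2O, rt
Reagents that add atoms: tert-butyldimethylsilyl chloride, CC(C)(C)[Si](C)(C)Cl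
Why: Silylation of both acidic OH groups followed by selective hydrolysis of the much more labile silyl ester leaves the aryl silyl ether as phenol protection.

Step 13
Reactants: 21 (E)-3-[4-(tert-butyldimethylsilyloxy)phenyl]prop-2-enoic acid; 18 eudesm-4(15)-en-6α-ol
Product: 23 (1S,2S,4aR,8aS)-2-isopropyl-4a-methyl-8-methylidenedecahydronaphthalen-1-yl (E)-3-[4-(tert-butyldimethylsilyloxy)phenyl]prop-2-enoate, via mixed anhydride 22 (not isolated)
Conditions: 2,4,6-trichlorobenzoyl chloride, Et3N, THF, rt; then 18, DMAP, toluene, rt → 60 °C
Reagents that add atoms: none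
Why: Yamaguchi esterification: DMAP attacks the cinnamoyl carbonyl of the mixed anhydride and the resulting acylpyridinium acylates the hindered equatorial 6α-alcohol with retention at C6 and with the (E) alkene intact.

Step 14
Reactants: 23 silyl-protected coumarate
Product: 24 (1S,2S,4aR,8aS)-2-isopropyl-4a-methyl-8-methylidenedecahydronaphthalen-1-yl (E)-3-(4-hydroxyphenyl)prop-2-enoate (target)
Conditions: TBAF, AcOH, THF, 0 °C
Reagents that add atoms: none
Why: Buffered fluoride desilylation cleaves the aryl silyl ether far faster than it could attack the hindered cinnamate or isomerise the exocyclic alkene.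

**Compound list**

1 | allyl acetoacetate | C=CCOC(=O)CC(C)=O | starting material
2 | 2-(2-bromoethyl)-2-methyl-1,3-dioxolane | CC1(CCBr)OCCO1 | starting material
3 | allyl 6-(2-methyl-1,3-dioxolan-2-yl)-3-oxohexanoate | C=CCOC(=O)CC(=O)CCCC1(C)OCCO1 | intermediate
4 | allyl 3,7-dioxooctanoate | C=CCOC(=O)CC(=O)CCCC(C)=O | intermediate
5 | allyl 2-methyl-6-oxocyclohex-1-ene-1-carboxylate | C=CCOC(=O)C1=C(C)CCCC1=O | intermediate
6 | isovaleraldehyde | CC(C)CC=O | starting material
7 | N-(3-methylbutylidene)cyclohexanamine | CC(C)C/C=N/C1CCCCC1 | intermediate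
8 | acetaldehyde | CC=O | starting material
9 | 3-[(cyclohexylimino)methyl]-4-methylpentan-2-ol (aldol imine, diastereomers) | CC(O)C(C=NC1CCCCC1)C(C)C | intermediate
10 | (E)-2-isopropylbut-2-enal | C/C=C(/C=O)C(C)C | intermediate
11 | (E)-1-(tert-butyldimethylsilyloxy)-2-isopropylbuta-1,3-diene | C=C/C(C(C)C)=C/O[Si](C)(C)C(C)(C)C | intermediate
12 | allyl (4aR,8S,8aS)-8-(tert-butyldimethylsilyloxy)-7-isopropyl-4a-methyl-1-oxo-1,2,3,4,4a,5,8,8a-octahydronaphthalene-8a-carboxylate | O=C1CCC[C@]2(C)CC=C(C(C)C)[C@H](O[Si](C)(C)C(C)(C)C)[C@]12C(=O)OCC=C | intermediate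
13 | (4aR,8S,8aS)-8-(tert-butyldimethylsilyloxy)-7-isopropyl-4a-methyl-1-oxo-1,2,3,4,4a,5,8,8a-octahydronaphthalene-8a-carboxylic acid | O=C1CCC[C@]2(C)CC=C(C(C)C)[C@H](O[Si](C)(C)C(C)(C)C)[C@]12C(=O)O | intermediate
14 | (4aR,8R)-8-(tert-butyldimethylsilyloxy)-7-isopropyl-4a-methyl-3,4,4a,5,8,8a-hexahydronaphthalen-1(2H)-one, C5 (8a) epimers | O=C1CCC[C@]2(C)CC=C(C(C)C)[C@H](O[Si](C)(C)C(C)(C)C)C12 | intermediate
15 | (4aR,8R)-8-hydroxy-7-isopropyl-4a-methyl-3,4,4a,5,8,8a-hexahydronaphthalen-1(2H)-one, C5 (8a) epimers | O=C1CCC[C@]2(C)CC=C(C(C)C)[C@H](O)C12 | intermediate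
16 | (4aR,7S,8S)-8-hydroxy-7-isopropyl-4a-methyloctahydronaphthalen-1(2H)-one, C5 (8a) epimers | O=C1CCC[C@]2(C)CC[C@@H](C(C)C)[C@H](O)C12 | intermediate
17 | (4aR,7S,8S,8aS)-8-hydroxy-7-isopropyl-4a-methyloctahydronaphthalen-1(2H)-one | O=C1CCC[C@]2(C)CC[C@@H](C(C)C)[C@H](O)[C@@H]12 | intermediate
18 | (1S,2S,4aR,8aS)-2-isopropyl-4a-methyl-8-methylidenedecahydronaphthalen-1-ol | C=C1CCC[C@]2(C)CC[C@@H](C(C)C)[C@H](O)[C@@H]12 | intermediate
19 | p-coumaric acid | O=C(O)/C=C/c1ccc(O)cc1 | starting material
20 | tert-butyldimethylsilyl (E)-3-[4-(tert-butyldimethylsilyloxy)phenyl]prop-2-enoate | CC(C)(C)[Si](C)(C)OC(=O)/C=C/c1ccc(O[Si](C)(C)C(C)(C)C)cc1 | intermediate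
21 | (E)-3-[4-(tert-butyldimethylsilyloxy)phenyl]prop-2-enoic acid | O=C(O)/C=C/c1ccc(O[Si](C)(C)C(C)(C)C)cc1 | intermediate
22 | (E)-3-[4-(tert-butyldimethylsilyloxy)phenyl]prop-2-enoic 2,4,6-trichlorobenzoic anhydride | O=C(OC(=O)/C=C/c1ccc(O[Si](C)(C)C(C)(C)C)cc1)c1c(Cl)cc(Cl)cc1Cl | intermediate
23 | (1S,2S,4aR,8aS)-2-isopropyl-4a-methyl-8-methylidenedecahydronaphthalen-1-yl (E)-3-[4-(tert-butyldimethylsilyloxy)phenyl]prop-2-enoate | C=C1CCC[C@]2(C)CC[C@@H](C(C)C)[C@H](OC(=O)/C=C/c3ccc(O[Si](C)(C)C(C)(C)C)cc3)[C@@H]12 | intermediate
24 | (1S,2S,4aR,8aS)-2-isopropyl-4a-methyl-8-methylidenedecahydronaphthalen-1-yl (E)-3-(4-hydroxyphenyl)prop-2-enoate | C=C1CCC[C@]2(C)CC[C@@H](C(C)C)[C@H](OC(=O)/C=C/c3ccc(O)cc3)[C@@H]12 | target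

**Step count**

Total: 14 steps. Longest linear sequence: 11 steps (3, 4, 5, 6, 7, 8, 9, 10, 11, 13, 14 from isovaleraldehyde).

**Steps most likely to fail**

1. Step 6 (bears the label). The tetrasubstituted alkene may be too hindered for either bond-forming mode, the reaction may stop after a desilylative Michael addition, or face and endo control may be insufficient. The fallback forms the same two bonds stepwise by known reactions and sets out from diene 11. Hydrozirconation of its terminal vinyl group with Cp2Zr(H)Cl (1,2-addition to the less hindered double bond) gives an alkylzirconium species. Copper(I)/chiral phosphoramidite-catalysed asymmetric conjugate addition of this species to commercial 3-methylcyclohex-2-enone (TMSCl, Et2O) should set C10 and give (3R)-3-methyl-3-[3-(tert-butyldimethylsilyloxymethylidene)-4-methylpentyl]cyclohexan-1-one F1. Buffered TBAF should release 2-isopropyl-4-[(1R)-1-methyl-3-oxocyclohexyl]butanal F2 as C7 epimers. K2CO3 in MeOH should then close ring B by intramolecular aldol addition of the C5 enolate to the aldehyde under equilibrating conditions (C7 through the aldehyde enol, C5 and C6 through aldol reversibility). The route is rejoined at ketol 17, bypassing steps 6–10.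

2. Step 10. Under protic base the ketol may lose the C6 oxygen by E1cB dehydration, or the equilibrium may stop short of the trans isomer. The fallback sets out from 16 and replaces the separate equilibration by a dynamic olefination. TESCl/imidazole should give (4aR,7S,8S)-7-isopropyl-4a-methyl-8-(triethylsilyloxy)octahydronaphthalen-1(2H)-one F3 (C5 epimers). Wittig methylenation with excess Ph3P=CH2 (KOt-Bu, toluene, 80 °C) epimerises the ketone through its enolate while the trans-fused isomer olefinates faster, and should give eudesm-4(15)-en-6α-yl triethylsilyl ether F4. TBAF then gives alcohol 18, so that step 11 is bypassed as well.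

3. Step 11. The zinc/titanium methylene reagent may fail to add to the hindered C4 carbonyl beside the metal-bound C6 alkoxide, or the Lewis acids may promote retro-aldol cleavage. The fallback sets out from 17 and uses a Peterson olefination. Excess TMSCH2Li with CeCl3 (THF, –78 °C) adds to the carbonyl without enolisation and should give (4aR,7S,8S,8aS)-7-isopropyl-4a-methyl-1-(trimethylsilylmethyl)decahydronaphthalene-1,8-diol F5 (either C4 epimer). KH in THF (or aq. HF in MeCN) then eliminates silanolate and returns to 18.

Further compounds
F1 | step 6 | (3R)-3-methyl-3-[3-(tert-butyldimethylsilyloxymethylidene)-4-methylpentyl]cyclohexan-1-one | O=C1CCC[C@](C)(CC/C(=C/O[Si](C)(C)C(C)(C)C)C(C)C)C1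
F2 | step 6 | 2-isopropyl-4-[(1R)-1-methyl-3-oxocyclohexyl]butanal (C2 epimers) | O=C1CCC[C@](C)(CCC(C=O)C(C)C)C1
F3 | step 10 | (4aR,7S,8S)-7-isopropyl-4a-methyl-8-(triethylsilyloxy)octahydronaphthalen-1(2H)-one (C5 epimers) | O=C1CCC[C@]2(C)CC[C@@H](C(C)C)[C@H](O[Si](CC)(CC)CC)C12
F4 | step 10 | triethyl{[(1S,2S,4aR,8aS)-2-isopropyl-4a-methyl-8-methylidenedecahydronaphthalen-1-yl]oxy}silane | C=C1CCC[C@]2(C)CC[C@@H](C(C)C)[C@H](O[Si](CC)(CC)CC)[C@@H]12
F5 | step 11 | (4aR,7S,8S,8aS)-7-isopropyl-4a-methyl-1-(trimethylsilylmethyl)decahydronaphthalene-1,8-diol | C[Si](C)(C)CC1(O)CCC[C@]2(C)CC[C@@H](C(C)C)[C@H](O)[C@@H]12
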